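## Structural features

The target 17 is an unbranched decane, numbered here C1–C10 from the benzylic carbon. C1 carries a 3,4-dimethoxyphenyl ring (the only ring), C3 an acetoxy group, C5 a free hydroxyl group, and C6–C10 form a plain pentyl tail. The stereocentres C3 and C5 are separated only by the methylene C4 and are both S. Because the priority order at each is O > C4 > outer chain > H, (3S,5S) is the anti-1,3-diol. The fragile element is the secondary acetate on O3 with the free O5–H in a 1,3-relationship: base or strong acid can shift the acetyl group to O5 through a six-membered cyclic intermediate or remove it. The electron-rich dimethoxybenzene ring also argues against strong oxidants and hard Lewis acids late in the route. The real difficulty is twofold: absolute and relative control of two remote acyclic carbinol centres with no neighbouring handle, and telling two almost identical secondary oxygens apart so that only O3 is acylated. The key step exploits the fact that C3 and C5 are flanked only by methylenes (C2, C4, C6). With C2 and C6 written as chloromethyl groups, the segment C2–C6 becomes a C2-symmetric five-carbon unit whose two carbinol centres can be created together from an achiral 1,3-diketone. In that unit the centres are 2R,4R; this is the same spatial arrangement as 3S,5S in 17, since the descriptor changes only because CH2Cl outranks C4 while the alkyl chains that later replace chlorine do not.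

## Logic of the disconnections

17 from 16: the O5–H of 17 is traced back to an O5–Si bond. O3 and O5 are too similar for a selective mono-acetylation of the free diol, so O5 must be masked while O3 is acylated. The gain is that the regiochemical problem disappears. The demand is that the unmasking run in a medium that is neither basic nor strongly acidic, so that the acetyl group stays on O3; hence a triethylsilyl group, which leaves under buffered HF.

16 from 12 and 13: the C1–C2 bond and the O3–acetyl bond are cut in one operation. C1 is benzylic and becomes nucleophilic in 14, made from 13. C2 is the terminal oxirane carbon of 12, so the opening generates the O3 alkoxide 15 exactly where the acetyl group must go. The gain is that the arene, the two-carbon link and the acetate all arrive in one flask. The demands are formation of 14 without homocoupling, attack at the terminal carbon only, and acylation of 15 before work-up.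

12 from 11: the O5–Si bond is cut. This only prepares the differentiation used above; the demand is a silylation mild enough to leave the oxirane alone.

11 from 9 and 10: the C6–C7 bond is cut. C6 is a terminal oxirane carbon of 9, and the two oxiranes of 9 are exchanged by its C2 axis, so either one gives the same product. The gain is a symmetric five-carbon block plus a commercial four-carbon nucleophile. The demand is that the reaction stop after one opening.

9 from 7: the two oxirane C–O bonds to the terminal carbons (O3–C2 and O5–C6 in the numbering of 17) are cut. 9 is volatile and reactive and is best made just before use from storable, crystallisable 7. The demand is closure by attack of oxygen on CH2Cl, so that no bond at a stereocentre is broken.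

7 from 5: the C–H bonds at both carbinol carbons (C3–H and C5–H of 17) are cut. This is the strategic simplification: all stereochemistry of 17 is reduced to the choice of one catalyst antipode acting on an achiral, symmetric substrate. The demands are enantioselectivity, anti diastereoselectivity and inertness of the C–Cl bonds.

5 from 3, and 3 from 1 and 2: first the bond from the central carbon to the ester carbon is restored (retro-decarboxylation), then the bond between the central carbon and one chloroacetyl carbon is cut. The doubly activated central carbon is the natural nucleophile, and the ester is a removable activating group. The gain is two commercial pieces. The demands are C- rather than O-acylation and removal of the ester without water or base; this is why the tert-butyl ester is preferred to the ethyl ester.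

## Other disconnections considered

Alternative 1: The chain is cut between C3 and C4. Forward, the lithio derivative of 2-[2-(3,4-dimethoxyphenyl)ethyl]-1,3-dithiane A1 would attack the CH2 carbon of (S)-2-pentyloxirane A2. Benzyl bromide added to the same flask would cap the alkoxide, giving 2-[(2S)-2-(benzyloxy)heptyl]-2-[2-(3,4-dimethoxyphenyl)ethyl]-1,3-dithiane A3. Unmasking would give (5S)-5-(benzyloxy)-1-(3,4-dimethoxyphenyl)decan-3-one A4, to be reduced at C3, acetylated and debenzylated.
- In its favour: it is convergent, the dithiane–epoxide union is dependable, and C5 comes from a readily available enantiopure epoxide.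
- Better than the chosen plan: it needs no pressure hydrogenation, no volatile bis-epoxide and no mono-opening of a symmetric bis-electrophile. The final neutral hydrogenolysis of the benzyl ether also carries less risk of acetyl migration than a silyl cleavage.
- Against it here: the key step forms a C–C bond but no stereocentre. C3 must come from reducing A4, a ketone flanked by two methylenes (C2 and C4), where a chiral reagent finds little steric difference. Chelation through the C5 benzyloxy group favours the syn, hence wrong, isomer, and the reliable anti-selective directed reductions need a free O5–H, which would give up the O3/O5 distinction. Unmasking a dithiane beside an electron-rich arene needs thiophilic alkylating or oxidising reagents.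
- Comparison: mechanistically this is anionic SN2 chemistry with one purchased stereocentre, against one catalyst setting both centres with statistical amplification in the chosen plan. The step count is about equal (seven to eight), but the stereochemical weak point sits late and at the harder centre.

Alternative 2: The C3–O bond is made last but one by oxygen insertion. Forward, a buffered peracid would convert (3S,5S)-5-[(tert-butyldimethylsilyl)oxy]-3-[2-(3,4-dimethoxyphenyl)ethyl]decan-2-one A5 into (3S,5S)-5-[(tert-butyldimethylsilyl)oxy]-1-(3,4-dimethoxyphenyl)decan-3-yl acetate A6. The secondary carbon C3 migrates in preference to methyl and with retention.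
- In its favour: the migration is stereospecific and the acetate is born on O3, so no acylation selectivity is needed. On this point it is equal to the alkoxide trapping of the chosen plan.
- Better than the chosen plan: no symmetric bis-electrophile has to be opened once, and no pressure equipment is needed.
- Against it here: the problem is moved to A5, whose C3 is a carbon stereocentre next to a ketone. It must be built by an auxiliary-controlled alkylation or a comparable multistep sequence, it can epimerise on the way, and its 1,3-relationship to C5 needs a second independent asymmetric event. Oxygen insertion into a methyl sec-alkyl ketone is slow enough for peracid attack on the dimethoxyarene to compete.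
- Comparison: the final desilylation carries the same acetyl-migration hazard as step 8 (equal), with a silyl group that leaves less readily than the one in 16. The route would be clearly longer.

Alternative 3: The chain is cut between C2 and C3. Forward, (3S)-3-(benzyloxy)-1-bromooctyl acetate A7 (both configurations at C1, made from (3S)-3-(benzyloxy)octanal A10 and acetyl bromide) would couple with [2-(3,4-dimethoxyphenyl)ethyl]zinc bromide A8 under NiBr2·glyme and a chiral bis(oxazoline)-type ligand. The product would be (3S,5S)-5-(benzyloxy)-1-(3,4-dimethoxyphenyl)decan-3-yl acetate A9; hydrogenolysis would finish the synthesis.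
- In its favour and better than the chosen plan: it is the most convergent option. One mild catalytic step forms the C2–C3 bond, the C3 stereocentre and the correctly placed acetate, and the neutral final deprotection lowers the migration risk.
- Against it here: A10 needs its own asymmetric synthesis, and A7 is a moisture-sensitive geminal bromo ester. The catalyst would have to override an existing C5 stereocentre carrying a Lewis-basic benzyloxy group, a matched/mismatched situation for which the outcome cannot be taken for granted. The method also depends on a specialised ligand.
- Comparison: two independent sources of chirality replace the single catalyst of the chosen plan, whose second reduction also removes errors of the first. The step count is equal or slightly better (about six to seven), but the stereochemical outcome at C3 is less predictable.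

Key step: step 3

Remark on the chemistry: the sense of induction is assigned by analogy with 3-oxobutanoates, 4-chloro-3-oxobutanoates and pentane-2,4-dione, which RuCl2(BINAP) reduces with one common spatial sense. On that basis (S)-BINAP is expected to give 7; the sign of rotation of 7 should be checked before going on.

## Route

Step 1
Reactants: 1 tert-butyl 4-chloro-3-oxobutanoate; 2 chloroacetyl chloride
Product: 3 tert-butyl 4-chloro-2-(chloroacetyl)-3-oxobutanoate
Conditions: MgCl2 (1.0 equiv), pyridine (2.0 equiv), CH2Cl2, 0 °C; 2 (1.05 equiv), 0 °C; cold 1 M HCl work-up
Reagents that add atoms: none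
Why: Soft enolisation with MgCl2 and pyridine gives the magnesium chelate of 1, which is C-acylated by 2 (Claisen-type C-acylation of a β-keto ester); chelation suppresses O-acylation and self-alkylation at the chloromethyl group, and the cold acidic work-up avoids base-induced cyclisation of 3 to a furanone.

Step 2
Reactants: 3 tert-butyl 4-chloro-2-(chloroacetyl)-3-oxobutanoate
Product: 5 1,5-dichloropentane-2,4-dione, via 4-chloro-2-(chloroacetyl)-3-oxobutanoic acid 4 (not isolated)
Conditions: TsOH·H2O (5 mol %), toluene, 80 °C until gas evolution ends; distillation under reduced pressure
Reagents that add atoms: none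
Why: Acid-catalysed loss of 2-methylpropene from the tert-butyl ester (E1) gives acid 4, which decarboxylates through the usual six-membered enol transition state; without water or nucleophiles the retro-Claisen loss of a chloroacetyl group, the weak point of hydrolysing an ethyl ester, cannot intervene.

Step 3
Reactants: 5 1,5-dichloropentane-2,4-dione
Product: 7 (2R,4R)-1,5-dichloropentane-2,4-diol, via (4R)-1,5-dichloro-4-hydroxypentan-2-one 6 (not isolated)
Conditions: RuCl2[(S)-BINAP] (0.2 mol %, charged as [RuCl2((S)-BINAP)]2·NEt3), H2 (85 atm), MeOH, 80 °C; recrystallisation
Reagents that add atoms: none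
Why: Under H2 in methanol the precatalyst becomes a RuHCl(BINAP) species of divalent ruthenium; 5 binds through both carbonyl oxygens as a six-membered chelate, hydride passes to the carbonyl carbon inside the chelate and methanolysis releases hydroxy ketone 6. 6 binds again through its hydroxyl and remaining carbonyl and is reduced by the same catalyst, whose facial preference overrides the weak bias of the existing centre, so the second hydride arrives with the same spatial sense and the diol is anti. The closest known reaction type is the Noyori hydrogenation of 1,3-diketones and of 4-chloro-3-oxobutanoates with RuCl2(BINAP). No ring is closed. Both new stereocentres (C2 and C4 of 7, later C5 and C3 of 17) are controlled by the axial chirality of (S)-BINAP, whose equatorial P-phenyl groups block two diagonal quadrants; the descriptor is R because CH2Cl outranks the chain methylene. The step needs enantioselectivity, anti diastereoselectivity and preference for C=O over C–Cl; bidentate 1,3-dicarbonyl binding, which at 80 °C should dominate over chlorine-assisted binding, and the C2 symmetry of 5 (both carbonyls equivalent) secure them. Molecules reduced in the wrong sense in the first event end mostly as the meso diol, which crystallisation removes, so the enantiomeric purity of 7 should exceed the selectivity of a single reduction.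

Step 4
Reactants: 7 (2R,4R)-1,5-dichloropentane-2,4-diol
Product: 9 (2R,2'R)-2,2'-methylenebis(oxirane), via (2R)-1-chloro-3-[(2R)-oxiran-2-yl]propan-2-ol 8 (not isolated)
Conditions: powdered KOH (3 equiv), Et2O, rt; filtration; careful distillation under reduced pressure (volatile alkylating agent, closed handling)
Reagents that add atoms: none
Why: Twofold intramolecular Williamson etherification: each alkoxide displaces the neighbouring primary chloride (3-exo-tet), so no bond to a stereocentre is broken and both configurations are kept; the three-membered closure outruns five-membered attack on the distal CH2Cl.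

Step 5
Reactants: 9 (2R,2'R)-2,2'-methylenebis(oxirane); 10 n-butylmagnesium chloride
Product: 11 (2S)-1-[(2R)-oxiran-2-yl]heptan-2-ol
Conditions: 9 (1.4 equiv), CuI (10 mol %), THF, −40 °C; 10 (1.0 equiv, THF solution) added slowly; aq. NH4Cl; unreacted 9 recovered by distillation
Reagents that add atoms: none
Why: Copper-catalysed Grignard opening of a terminal epoxide (SN2 at the CH2 carbon by the butylcopper species of monovalent copper formed from 10 and CuI); the two oxiranes of 9 are homotopic, so only one mono-adduct can form, and the excess of 9 with slow addition of 10 holds back the second opening. The carbinol carbon is not touched; its descriptor changes from R to S only because the former oxirane CH2 now ranks below C4.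

Step 6
Reactants: 11 (2S)-1-[(2R)-oxiran-2-yl]heptan-2-ol
Product: 12 triethyl{[(2S)-1-[(2R)-oxiran-2-yl]heptan-2-yl]oxy}silane
Conditions: Et3SiCl (1.2 equiv), imidazole (2 equiv), CH2Cl2, 0 °C
Reagents that add atoms: chlorotriethylsilane, CC[Si](Cl)(CC)CC
Why: Imidazole-promoted silylation of the secondary alcohol; the oxirane is inert under these cold, neutral conditions, and the triethylsilyl group is chosen because it later leaves under milder conditions than a tert-butyldimethylsilyl group.

Step 7
Reactants: 12 triethyl{[(2S)-1-[(2R)-oxiran-2-yl]heptan-2-yl]oxy}silane; 13 3,4-dimethoxybenzyl chloride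
Product: 16 (3S,5S)-1-(3,4-dimethoxyphenyl)-5-[(triethylsilyl)oxy]decan-3-yl acetate, via 3,4-dimethoxybenzylmagnesium chloride 14 (not isolated), via chloromagnesium C3-alkoxide 15 (not isolated)
Conditions: 13 (2 equiv) added slowly to Mg turnings (4 equiv), THF, 0 °C; then 12 (1 equiv), CuI (10 mol %), THF, −30 °C; then Ac2O (5 equiv), DMAP (10 mol %), −30 °C to rt; aq. NaHCO3
Reagents that add atoms: acetic anhydride, CC(=O)OC(C)=O; magnesium, [Mg] (kept only in 14 and 15)
Why: Insertion of Mg into the benzylic C–Cl bond gives 14 (slow, cold, dilute addition to hold back Wurtz coupling); CuI-catalysed SN2 opening of the terminal oxirane carbon forms the C1–C2 bond and alkoxide 15 without touching the C3 stereocentre, and O-acylation of 15 by Ac2O places the acetyl group on O3 while O5 is silylated.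

Step 8
Reactants: 16 (3S,5S)-1-(3,4-dimethoxyphenyl)-5-[(triethylsilyl)oxy]decan-3-yl acetate
Product: 17 (3S,5S)-1-(3,4-dimethoxyphenyl)-5-hydroxydecan-3-yl acetate
Conditions: HF·pyridine, pyridine, THF, 0 °C (polyethylene vessel); aq. NaHCO3 quench at 0 °C
Reagents that add atoms: none
Why: Fluoride-assisted cleavage of the Si–O bond under weakly acidic, pyridine-buffered conditions (silyl ether deprotection); with no alkoxide and no strong acid present the acetate should neither migrate to O5 nor be cleaved, and no stereocentre is involved.

## Compound list

1 | tert-butyl 4-chloro-3-oxobutanoate | CC(C)(C)OC(=O)CC(=O)CCl | starting material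
2 | chloroacetyl chloride | ClCC(Cl)=O | starting material
3 | tert-butyl 4-chloro-2-(chloroacetyl)-3-oxobutanoate | CC(C)(C)OC(=O)C(C(=O)CCl)C(=O)CCl | intermediate
4 | 4-chloro-2-(chloroacetyl)-3-oxobutanoic acid (not isolated) | OC(=O)C(C(=O)CCl)C(=O)CCl | intermediate
5 | 1,5-dichloropentane-2,4-dione | ClCC(=O)CC(=O)CCl | intermediate
6 | (4R)-1,5-dichloro-4-hydroxypentan-2-one (not isolated) | ClCC(=O)C[C@H](CCl)O | intermediate
7 | (2R,4R)-1,5-dichloropentane-2,4-diol | ClC[C@H](O)C[C@H](CCl)O | intermediate
8 | (2R)-1-chloro-3-[(2R)-oxiran-2-yl]propan-2-ol (not isolated) | ClC[C@H](O)C[C@@H]1CO1 | intermediate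
9 | (2R,2'R)-2,2'-methylenebis(oxirane), i.e. (2R,4R)-1,2:4,5-diepoxypentane | C1O[C@@H]1C[C@@H]1CO1 | intermediate
10 | n-butylmagnesium chloride | CCCC[Mg]Cl | starting material
11 | (2S)-1-[(2R)-oxiran-2-yl]heptan-2-ol | CCCCC[C@H](O)C[C@@H]1CO1 | intermediate
12 | triethyl{[(2S)-1-[(2R)-oxiran-2-yl]heptan-2-yl]oxy}silane | CCCCC[C@H](O[Si](CC)(CC)CC)C[C@@H]1CO1 | intermediate
13 | 3,4-dimethoxybenzyl chloride | COc1ccc(CCl)cc1OC | starting material
14 | 3,4-dimethoxybenzylmagnesium chloride (not isolated) | COc1ccc(C[Mg]Cl)cc1OC | intermediate
15 | chloromagnesium (3S,5S)-1-(3,4-dimethoxyphenyl)-5-[(triethylsilyl)oxy]decan-3-olate (not isolated) | CCCCC[C@H](O[Si](CC)(CC)CC)C[C@H](CCc1ccc(OC)c(OC)c1)O[Mg]Cl | intermediate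
16 | (3S,5S)-1-(3,4-dimethoxyphenyl)-5-[(triethylsilyl)oxy]decan-3-yl acetate | CCCCC[C@H](O[Si](CC)(CC)CC)C[C@H](CCc1ccc(OC)c(OC)c1)OC(C)=O | intermediate
17 | (3S,5S)-1-(3,4-dimethoxyphenyl)-5-hydroxydecan-3-yl acetate | CCCCC[C@H](O)C[C@H](CCc1ccc(OC)c(OC)c1)OC(C)=O | target

## Step count and least certain steps

Total step count: 8. Longest linear sequence: 8 steps (1 and 2 to 17); 13 enters in step 7 through 14, which is made in the flask.

Step 3 (key step). What may go wrong: chlorine-assisted binding of the substrate could compete with dicarbonyl chelation and lower the facial selectivity of the first hydride transfer. Hydrogenolysis or solvolysis of a C–Cl bond could release HCl and deactivate the catalyst. The second reduction could stall. Fallback, from 5 back to 7 without the double hydrogenation: an NADPH-dependent alcohol dehydrogenase of the enantiopreference that gives the 4R alcohol (isopropanol as hydride donor, phosphate buffer, 30 °C) reduces one carbonyl of 5, and 6 is isolated. Me4NBH(OAc)3 in MeCN/AcOH at −30 °C (Evans–Saksena reduction) then delivers hydride intramolecularly from boron bound to the C4 oxygen and sets the second centre anti, giving 7. The first centre then comes from an enzyme and the second from substrate control; no compound outside the list is made.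

Step 7. What may go wrong: Wurtz-type homocoupling while the electron-rich benzylic chloride is converted into 14. Acylation of the magnesium alkoxide 15 may be incomplete, or surplus 14 may consume the Ac2O. MgCl2 may open the oxirane to a chlorohydrin. Fallback, from 12 to 16, replacing the benzylic Grignard reagent by a stabilised benzylic anion:
- 2-(3,4-dimethoxyphenyl)-1,3-dithiane F1 is made from 3,4-dimethoxybenzaldehyde and propane-1,3-dithiol with BF3·OEt2.
- F1 is lithiated (n-BuLi, THF, −30 °C) and opens 12 at the terminal carbon, giving (2R,4S)-1-[2-(3,4-dimethoxyphenyl)-1,3-dithian-2-yl]-4-[(triethylsilyl)oxy]nonan-2-ol F2. The spatial arrangement is the same as in 16; the descriptor at the carbinol is R only because the dithianylmethyl branch outranks C3.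
- Raney Ni in EtOH removes the sulfur, giving (3S,5S)-1-(3,4-dimethoxyphenyl)-5-[(triethylsilyl)oxy]decan-3-ol F3.
- Ac2O, DMAP and pyridine in CH2Cl2 convert F3 into 16.

Step 5. What may go wrong: a second opening of the mono-adduct (over-addition), and loss of volatile 9 on handling and recovery. Fallback, from 7 to 11, desymmetrising before any C–C bond is made:
- MeC(OMe)3 with catalytic pyridinium p-toluenesulfonate in CH2Cl2 converts 7 into (4R,6R)-4,6-bis(chloromethyl)-2-methoxy-2-methyl-1,3-dioxane F4.
- Aqueous AcOH opens F4 to (2R,4R)-1,5-dichloro-4-hydroxypentan-2-yl acetate F5. The cyclic orthoester can collapse only to a monoester, and acetyl migration in F5 is degenerate because of the C2 symmetry.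
- NaH (1 equiv) in THF at 0 °C closes the free chlorohydrin, giving (2R)-1-chloro-3-[(2R)-oxiran-2-yl]propan-2-yl acetate F6, which has a single oxirane.
- 10 with CuI (10 mol %) in THF at −78 °C opens F6 to (2R,4S)-1-chloro-4-hydroxynonan-2-yl acetate F7. Any acetyl-shifted isomer converges in the next operation.
- K2CO3 in MeOH at 0 °C removes the acetate and closes the oxirane, giving 11.

Step 8. What may go wrong: migration of the acetyl group from O3 to O5 once O5 is free, or partial loss of the acetate, if the medium drifts basic on quenching or the cleavage needs prolonged exposure to HF. Fallback, from 11 to 17, with a protecting group removed under neutral, non-nucleophilic conditions: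
- NaH, benzyl bromide and catalytic Bu4NI in THF at 0 °C convert 11 into (2R)-2-[(2S)-2-(benzyloxy)heptyl]oxirane F8.
- The operations of step 7 (14, CuI, then Ac2O) convert F8 into (3S,5S)-5-(benzyloxy)-1-(3,4-dimethoxyphenyl)decan-3-yl acetate F9, the same compound as A9.
- H2 (1 atm) over Pd/C in EtOAc cleaves the benzyl ether and gives 17.

Step 1. What may go wrong: O-acylation in place of C-acylation, self-alkylation of the enolate at a chloromethyl group, and cyclisation of the acylated product by intramolecular O-alkylation if the medium becomes basic. Fallback, from 2 to 5, bypassing steps 1 and 2: AlCl3-mediated double C-acylation of vinyl acetate with two equivalents of 2 in CH2Cl2 (0 °C to rt), followed by aqueous acidic work-up in which the former CH carbon of vinyl acetate is lost as formic acid. This is a known entry to symmetrical 1,3-diketones. Crude 5 is captured with aqueous Cu(OAc)2 as the crystalline divalent copper chelate bis(1,5-dichloropentane-2,4-dionato)copper F10, filtered, and released as 5 with dilute H2SO4 in Et2O before distillation.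

## Further compounds

F0 | step 3 | none | none
F1 | step 7 | 2-(3,4-dimethoxyphenyl)-1,3-dithiane | COc1ccc(C2SCCCS2)cc1OC
F2 | step 7 | (2R,4S)-1-[2-(3,4-dimethoxyphenyl)-1,3-dithian-2-yl]-4-[(triethylsilyl)oxy]nonan-2-ol | CCCCC[C@H](O[Si](CC)(CC)CC)C[C@@H](O)CC1(c2ccc(OC)c(OC)c2)SCCCS1
F3 | step 7 | (3S,5S)-1-(3,4-dimethoxyphenyl)-5-[(triethylsilyl)oxy]decan-3-ol | CCCCC[C@H](O[Si](CC)(CC)CC)C[C@H](CCc1ccc(OC)c(OC)c1)O
F4 | step 5 | (4R,6R)-4,6-bis(chloromethyl)-2-methoxy-2-methyl-1,3-dioxane | COC1(C)O[C@@H](CCl)C[C@H](CCl)O1
F5 | step 5 | (2R,4R)-1,5-dichloro-4-hydroxypentan-2-yl acetate | ClC[C@H](O)C[C@H](CCl)OC(C)=O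
F6 | step 5 | (2R)-1-chloro-3-[(2R)-oxiran-2-yl]propan-2-yl acetate | ClC[C@H](OC(C)=O)C[C@@H]1CO1
F7 | step 5 | (2R,4S)-1-chloro-4-hydroxynonan-2-yl acetate | CCCCC[C@H](O)C[C@H](CCl)OC(C)=O
F8 | step 8 | (2R)-2-[(2S)-2-(benzyloxy)heptyl]oxirane | CCCCC[C@H](OCc1ccccc1)C[C@@H]1CO1
F9 | step 8 | (3S,5S)-5-(benzyloxy)-1-(3,4-dimethoxyphenyl)decan-3-yl acetate | CCCCC[C@H](OCc1ccccc1)C[C@H](CCc1ccc(OC)c(OC)c1)OC(C)=O
F10 | step 1 | bis(1,5-dichloropentane-2,4-dionato)copper | ClCC(=O)/C=C(/CCl)O[Cu]O/C(CCl)=C\C(=O)CCl
A1 | alternative 1 | 2-[2-(3,4-dimethoxyphenyl)ethyl]-1,3-dithiane | COc1ccc(CCC2SCCCS2)cc1OC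
A2 | alternative 1 | (S)-2-pentyloxirane | CCCCC[C@H]1CO1
A3 | alternative 1 | 2-[(2S)-2-(benzyloxy)heptyl]-2-[2-(3,4-dimethoxyphenyl)ethyl]-1,3-dithiane | CCCCC[C@H](OCc1ccccc1)CC1(CCc2ccc(OC)c(OC)c2)SCCCS1
A4 | alternative 1 | (5S)-5-(benzyloxy)-1-(3,4-dimethoxyphenyl)decan-3-one | CCCCC[C@H](OCc1ccccc1)CC(=O)CCc1ccc(OC)c(OC)c1
A5 | alternative 2 | (3S,5S)-5-[(tert-butyldimethylsilyl)oxy]-3-[2-(3,4-dimethoxyphenyl)ethyl]decan-2-one | CCCCC[C@H](O[Si](C)(C)C(C)(C)C)C[C@H](CCc1ccc(OC)c(OC)c1)C(C)=O
A6 | alternative 2 | (3S,5S)-5-[(tert-butyldimethylsilyl)oxy]-1-(3,4-dimethoxyphenyl)decan-3-yl acetate | CCCCC[C@H](O[Si](C)(C)C(C)(C)C)C[C@H](CCc1ccc(OC)c(OC)c1)OC(C)=O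
A7 | alternative 3 | (3S)-3-(benzyloxy)-1-bromooctyl acetate (both configurations at C1) | CCCCC[C@H](OCc1ccccc1)CC(Br)OC(C)=O
A8 | alternative 3 | [2-(3,4-dimethoxyphenyl)ethyl]zinc bromide | COc1ccc(CC[Zn]Br)cc1OC
A9 | alternative 3 | (3S,5S)-5-(benzyloxy)-1-(3,4-dimethoxyphenyl)decan-3-yl acetate | CCCCC[C@H](OCc1ccccc1)C[C@H](CCc1ccc(OC)c(OC)c1)OC(C)=O
A10 | alternative 3 | (3S)-3-(benzyloxy)octanal | CCCCC[C@H](OCc1ccccc1)CC=O
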